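**Strategy.** Everything rests on reading the lactone O–C(=O) unit of the seven-membered dioxepinone (ring C) as one molecule of CO2 held between two aryl carbons that both lie ortho to the diaryl ether oxygen: the carbon of ring A (the ring bearing methyl and CO2H) next to the methyl-bearing carbon, and the carbon of ring B (the phthalide ring) para to the phthalide carbonyl. The key step inserts CO2 there in one flask: iodine–magnesium exchange on ring A, carboxylation (aryl–carbonyl bond), then copper-mediated coupling of the new carboxylate with the ring B bromide (oxygen–aryl bond). Its precursor is a protected iodo/bromo diaryl ether, made by fluoride displacement between two separately built arenes.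

Key step: step 11

Assumption: 1 and 6 are taken as commercial; the target has no stereocentre; ring positions are called a1 (C–CH3), a2 (C–H), a3 (C–OH), a4 (C–CO2H), a5 (C–O ether), a6 (C–C(=O) of ring C) on ring A, and b1 (C–O of the ring C ester), b2 (C–CH2OH), b3 (C–OH), b4 (C–C(=O) of the phthalide), b5 (C–CH2 of the phthalide), b6 (C–O ether) on ring B.

**Route**

Step 1
Reactants: 1 3-fluoro-5-methylphenol
Product: 2 1-fluoro-3-(methoxymethoxy)-5-methylbenzene
Conditions: MOMCl, i-Pr2NEt, CH2Cl2, 0 °C to rt
Reagents that add atoms: chloromethyl methyl ether (MOMCl), COCCl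
Why: O-alkylation of the phenol (MOM protection) should give a base-stable acetal that also directs the metalation of step 2.

Step 2
Reactants: 2 1-fluoro-3-(methoxymethoxy)-5-methylbenzene
Product: 4 2-fluoro-6-(methoxymethoxy)-4-methylbenzaldehyde, via aryllithium 3 (not isolated)
Conditions: n-BuLi, THF, −78 °C; DMF, −78 to 0 °C; aq. NH4Cl
Reagents that add atoms: N,N-dimethylformamide (DMF), CN(C)C=O
Why: Directed ortho-metalation should occur at the only carbon flanked by both fluorine and the MOM ether (future a4), and Bouveault formylation of the aryllithium installs the carbon of the ring A carboxyl.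

Step 3
Reactants: 4 2-fluoro-6-(methoxymethoxy)-4-methylbenzaldehyde
Product: 5 2-fluoro-3-iodo-6-(methoxymethoxy)-4-methylbenzaldehyde
Conditions: NIS, TFA (20 mol%), MeCN, rt
Reagents that add atoms: N-iodosuccinimide (NIS), O=C1CCC(=O)N1I
Why: Electrophilic aromatic iodination should go para to the MOM ether (as in 3-fluoroanisole), which is the carbon between fluorine and methyl (a6) and is also meta to the aldehyde.

Step 4
Reactants: 6 diethyl 2,5-dihydroxyterephthalate
Product: 7 2,5-bis(hydroxymethyl)benzene-1,4-diol
Conditions: LiAlH4, THF, 0 °C to reflux; 1 M HCl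
Reagents that add atoms: none
Why: Hydride reduction of both aryl esters to benzylic alcohols should proceed cleanly because the phenoxides are inert to LiAlH4.

Step 5
Reactants: 7 2,5-bis(hydroxymethyl)benzene-1,4-diol
Product: 8 2,2,7,7-tetramethyl-4H,9H-benzo[1,2-d:4,5-d']bis([1,3]dioxine)
Conditions: 2,2-dimethoxypropane, p-TsOH·H2O (cat.), acetone, rt
Reagents that add atoms: 2,2-dimethoxypropane, COC(C)(C)OC
Why: Acid-catalysed transketalisation should close a six-membered 1,3-benzodioxin on each ortho-hydroxybenzyl alcohol unit and remove the air-sensitive hydroquinone.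

Step 6
Reactants: 8 2,2,7,7-tetramethyl-4H,9H-benzo[1,2-d:4,5-d']bis([1,3]dioxine)
Product: 9 5,10-dibromo-2,2,7,7-tetramethyl-4H,9H-benzo[1,2-d:4,5-d']bis([1,3]dioxine)
Conditions: NBS (2.2 equiv), DMF, 0 °C to rt, dark
Reagents that add atoms: N-bromosuccinimide (NBS), O=C1CCC(=O)N1Br
Why: Electrophilic aromatic bromination can only occur at the two remaining ring carbons, each ortho to an ether oxygen, so the symmetric dibromide should result.

Step 7
Reactants: 9 5,10-dibromo-2,2,7,7-tetramethyl-4H,9H-benzo[1,2-d:4,5-d']bis([1,3]dioxine)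
Product: 12 5-bromo-4-hydroxy-phthalide 6,7-acetonide (5-bromo-4,7-dihydroxy-6-(hydroxymethyl)isobenzofuran-1(3H)-one with O7 and the C6 CH2O bridged by CMe2), via monolithio bis-acetonide 10 (not isolated), via bromo acid 11 (not isolated)
Conditions: n-BuLi (1.0 equiv), THF, −78 °C; CO2; then p-TsOH·H2O (1.2 equiv), acetone, rt
Reagents that add atoms: carbon dioxide, O=C=O
Why: A single bromine–lithium exchange on the symmetric dibromide (both bromides are equivalent) and carboxylation should give the acid, which under acid lactonises irreversibly onto the only ortho CH2O (phthalide formation, loss of acetone) and frees the phenol next to bromine, while the other acetonide persists in acetone.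

Step 8
Reactants: 5 2-fluoro-3-iodo-6-(methoxymethoxy)-4-methylbenzaldehyde; 12 5-bromo-4-hydroxy-phthalide 6,7-acetonide
Product: 13 2-[(5-bromo-phthalide-6,7-acetonide-4-yl)oxy]-3-iodo-6-(methoxymethoxy)-4-methylbenzaldehyde
Conditions: Cs2CO3, DMSO, 90 °C
Reagents that add atoms: none
Why: Nucleophilic aromatic substitution (addition–elimination) of the caesium phenoxide at the single fluoride, activated by the coplanar ortho-formyl group, should form the a5–O–b6 ether without touching the aryl iodide or bromide.

Step 9
Reactants: 13 diaryl ether aldehyde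
Product: 14 2-[(5-bromo-phthalide-6,7-acetonide-4-yl)oxy]-3-iodo-6-(methoxymethoxy)-4-methylbenzoic acid
Conditions: NaClO2, NaH2PO4, 2-methyl-2-butene, t-BuOH/H2O, rt
Reagents that add atoms: sodium chlorite, [Na+].[O-]Cl=O
Why: Pinnick oxidation should convert the hindered aryl aldehyde into the acid at about pH 4 without harming the halides, the MOM ether or the acetonide.

Step 10
Reactants: 14 diaryl ether acid
Product: 15 tert-butyl 2-[(5-bromo-phthalide-6,7-acetonide-4-yl)oxy]-3-iodo-6-(methoxymethoxy)-4-methylbenzoate
Conditions: Me2NCH(Ot-Bu)2, toluene, 80 °C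
Reagents that add atoms: N,N-dimethylformamide di-tert-butyl acetal, CN(C)C(OC(C)(C)C)OC(C)(C)C
Why: tert-Butyl esterification by O-alkylation of the carboxylate is insensitive to the two ortho substituents and runs under neutral conditions that spare the acetals.

Step 11
Reactants: 15 tert-butyl iodo/bromo diaryl ether ester
Product: 18 protected conneotricone (ring A tert-butyl ester and MOM ether and ring B acetonide), via arylmagnesium chloride 16 (not isolated), via magnesium carboxylate 17 (not isolated)
Conditions: i-PrMgCl·LiCl (1.1 equiv), THF, −40 to −20 °C; CO2 (1 atm), −40 °C to rt; THF removed; Cs2CO3 (1.5 equiv), CuTC [Cu(O2CC4H3S), monovalent copper] (30 mol%), DMF, 110 °C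
Reagents that add atoms: carbon dioxide, O=C=O
Why: i-PrMgCl·LiCl should exchange the ring A iodide (the most reactive carbon–halogen bond, ortho to the aryloxy oxygen) much faster than the ring B bromide, and the aryl Grignard adds to CO2 to form the a6–carbonyl bond and a magnesium carboxylate. After the change to DMF, monovalent copper should add oxidatively to the b1–Br bond, which is activated by the para phthalide carbonyl, and C–O reductive elimination with the tethered carboxylate forms the oxygen–b1 bond. The closest known reaction types are the halogen–magnesium exchange/carboxylation of functionalised aryl iodides and the Ullmann-type (Hurtley-type) copper-mediated lactonisation of 2-halobiaryl-2'-carboxylic acids to benzo[c]chromenones. Ring C closes by intramolecular C(aryl)–O coupling in a 7-exo sense, the diaryl ether oxygen holding both reacting carbons ortho to it. No stereocentre is formed. The step needs iodine-over-bromine selectivity in the exchange and reaction of one carboxyl only, which are secured by the two different halogens and by the tert-butyl ester that masks the a4 carboxyl.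

Step 12
Reactants: 18 protected conneotricone
Product: 19 conneotricone
Conditions: TFA/H2O (9:1), rt
Reagents that add atoms: none
Why: Acidolysis should cleave the tert-butyl ester (loss of isobutene), the MOM ether and the isopropylidene acetal in one operation, while both aryl lactones are stable to acid.

**Compound list**

1 | 3-fluoro-5-methylphenol | Cc1cc(O)cc(F)c1 | starting material
2 | 1-fluoro-3-(methoxymethoxy)-5-methylbenzene | Cc1cc(OCOC)cc(F)c1 | intermediate
3 | [2-fluoro-6-(methoxymethoxy)-4-methylphenyl]lithium | Cc1cc(OCOC)c([Li])c(F)c1 | intermediate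
4 | 2-fluoro-6-(methoxymethoxy)-4-methylbenzaldehyde | Cc1cc(OCOC)c(C=O)c(F)c1 | intermediate
5 | 2-fluoro-3-iodo-6-(methoxymethoxy)-4-methylbenzaldehyde | Cc1cc(OCOC)c(C=O)c(F)c1I | intermediate
6 | diethyl 2,5-dihydroxyterephthalate | CCOC(=O)c1cc(O)c(C(=O)OCC)cc1O | starting material
7 | 2,5-bis(hydroxymethyl)benzene-1,4-diol | OCc1cc(O)c(CO)cc1O | intermediate
8 | 2,2,7,7-tetramethyl-4H,9H-benzo[1,2-d:4,5-d']bis([1,3]dioxine) | CC1(C)OCc2cc3OC(C)(C)OCc3cc2O1 | intermediate
9 | 5,10-dibromo-2,2,7,7-tetramethyl-4H,9H-benzo[1,2-d:4,5-d']bis([1,3]dioxine) | CC1(C)OCc2c(Br)c3OC(C)(C)OCc3c(Br)c2O1 | intermediate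
10 | 5-bromo-10-lithio-2,2,7,7-tetramethyl-4H,9H-benzo[1,2-d:4,5-d']bis([1,3]dioxine) | CC1(C)OCc2c(Br)c3OC(C)(C)OCc3c([Li])c2O1 | intermediate
11 | 10-bromo-2,2,7,7-tetramethyl-4H,9H-benzo[1,2-d:4,5-d']bis([1,3]dioxine)-5-carboxylic acid | CC1(C)OCc2c(Br)c3OC(C)(C)OCc3c(C(=O)O)c2O1 | intermediate
12 | 5-bromo-4-hydroxy-phthalide 6,7-acetonide (5-bromo-4,7-dihydroxy-6-(hydroxymethyl)isobenzofuran-1(3H)-one, O7 and C6 CH2O bridged by CMe2, C4 OH free) | Brc1c2COC(C)(C)Oc2c2C(=O)OCc2c1O | intermediate
13 | 2-[(5-bromo-phthalide-6,7-acetonide-4-yl)oxy]-3-iodo-6-(methoxymethoxy)-4-methylbenzaldehyde | Cc1cc(OCOC)c(C=O)c(Oc2c(Br)c3COC(C)(C)Oc3c3C(=O)OCc23)c1I | intermediate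
14 | 2-[(5-bromo-phthalide-6,7-acetonide-4-yl)oxy]-3-iodo-6-(methoxymethoxy)-4-methylbenzoic acid | Cc1cc(OCOC)c(C(=O)O)c(Oc2c(Br)c3COC(C)(C)Oc3c3C(=O)OCc23)c1I | intermediate
15 | tert-butyl 2-[(5-bromo-phthalide-6,7-acetonide-4-yl)oxy]-3-iodo-6-(methoxymethoxy)-4-methylbenzoate | Cc1cc(OCOC)c(C(=O)OC(C)(C)C)c(Oc2c(Br)c3COC(C)(C)Oc3c3C(=O)OCc23)c1I | intermediate
16 | arylmagnesium chloride from 15 (MgCl at a6) | Cc1cc(OCOC)c(C(=O)OC(C)(C)C)c(Oc2c(Br)c3COC(C)(C)Oc3c3C(=O)OCc23)c1[Mg]Cl | intermediate
17 | chloromagnesium carboxylate (CO2MgCl at a6) | Cc1cc(OCOC)c(C(=O)OC(C)(C)C)c(Oc2c(Br)c3COC(C)(C)Oc3c3C(=O)OCc23)c1C(=O)O[Mg]Cl | intermediate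
18 | protected conneotricone (a4 tert-butyl ester, a3 MOM ether, b2/b3 acetonide) | Cc1cc(OCOC)c(C(=O)OC(C)(C)C)c2c1C(=O)Oc1c3COC(C)(C)Oc3c3c(c1O2)COC3=O | intermediate
19 | conneotricone | Cc1cc(O)c(C(=O)O)c2c1C(=O)Oc1c(CO)c(O)c3c(c1O2)COC3=O | target

**Step count and risks**

Total steps: 12. Longest linear sequence: 9 steps (steps 4 to 12, from 6).

Steps most likely to fail:

1. Step 11 (key step). The doubly ortho-flanked carboxylate may lose CO2 at the temperature the copper coupling needs, oxidative addition at the hindered bromide may be slow, and magnesium may migrate to ring B by bromine–magnesium exchange before CO2 is captured. Fallback: starting from 15, the exchange and carboxylation are run as above and quenched with dilute acid to isolate the diaryl ether carboxylic acid F1. F1 is then cyclised at room temperature by light-driven nickel catalysis (Ir(ppy)3 with trivalent iridium, NiBr2·glyme with divalent nickel, 4,4'-di-tert-butyl-2,2'-bipyridine, N-tert-butylisopropylamine, DMF, blue light), a carboxylate O-arylation of aryl bromides that avoids heating; this returns to the route at 18.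

2. Step 8. Addition–elimination may be slow because both the phenoxide oxygen and the fluorinated carbon are flanked on both sides, so that base-induced degradation of the aldehyde competes. Fallback: starting from 4, nitration para to the MOM ether (NO2BF4, 2,6-di-tert-butyl-4-methylpyridine, MeCN, −30 °C) should give the nitro aldehyde F2, whose fluoride is activated by both ortho-nitro and ortho-formyl groups and should react with 12 (Cs2CO3, DMF, rt) to give the nitro diaryl ether F3. Reduction (Fe, NH4Cl, EtOH/H2O) gives the aniline F4, and aprotic Sandmeyer-type iodo-dediazoniation (t-BuONO, I2, MeCN) returns to the route at 13.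

3. Step 7. Exchange on the dibromide may be incomplete or double, and the second acetonide may be lost by hydrolysis during the acid-driven lactonisation. Fallback: starting from 9, the exchange and carboxylation are followed by full hydrolysis with aqueous HCl in THF to the unprotected bromophthalide triol F5. Only its ortho-hydroxybenzyl alcohol unit can form a six-membered ketal, so treatment with 2,2-dimethoxypropane and pyridinium p-toluenesulfonate in acetone should return to the route at 12.

Further compounds
F1 | step 11 | 3-[(5-bromo-phthalide-6,7-acetonide-4-yl)oxy]-2-(tert-butoxycarbonyl)-1-(methoxymethoxy)-5-methylbenzene-4-carboxylic acid (a6 carboxylic acid of 15) | Cc1cc(OCOC)c(C(=O)OC(C)(C)C)c(Oc2c(Br)c3COC(C)(C)Oc3c3C(=O)OCc23)c1C(=O)O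
F2 | step 8 | 2-fluoro-6-(methoxymethoxy)-4-methyl-3-nitrobenzaldehyde | Cc1cc(OCOC)c(C=O)c(F)c1[N+](=O)[O-]
F3 | step 8 | 2-[(5-bromo-phthalide-6,7-acetonide-4-yl)oxy]-6-(methoxymethoxy)-4-methyl-3-nitrobenzaldehyde | Cc1cc(OCOC)c(C=O)c(Oc2c(Br)c3COC(C)(C)Oc3c3C(=O)OCc23)c1[N+](=O)[O-]
F4 | step 8 | 3-amino-2-[(5-bromo-phthalide-6,7-acetonide-4-yl)oxy]-6-(methoxymethoxy)-4-methylbenzaldehyde | Cc1cc(OCOC)c(C=O)c(Oc2c(Br)c3COC(C)(C)Oc3c3C(=O)OCc23)c1N
F5 | step 7 | 5-bromo-4,7-dihydroxy-6-(hydroxymethyl)isobenzofuran-1(3H)-one | O=C1OCc2c(O)c(Br)c(CO)c(O)c21
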